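**Retrosynthetic overview**
1. The target is an achiral tridepside. Ring A is the benzoic acid terminus, ring B the central 2-methoxy-3,5,6-trimethylbenzoyl unit, ring C the 2,4-dihydroxy-3,6-dimethylbenzoyl terminus. Both aryl ester C(=O)–O bonds are cut; no ring is formed in the route, all three benzene rings come from commercial arenes.
2. The strategy rests on ring A: C1 (CO2H), C2 (OMe) and C6 (CH3) are three neighbouring carbons. This is the pattern left when CH3 and CO2 add across the C1–C6 bond of an aryne whose C2 carries OMe.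
3. Ring A: 2,6-dimethoxytoluene is borylated and chlorinated at C4, mono-demethylated and silylated; the aryne step follows, then benzyl ester formation and desilylation give the ring A phenol.
4. Rings B and C both come from 2,5-dimethylresorcinol through one aldehyde; the aldehyde groups serve as masked carboxyls.
5. Assembly order: ring C acid + ring B hydroxy-aldehyde, oxidation to the ring B–ring C acid, esterification with the ring A phenol, hydrogenolysis of three benzyl groups.

Key step: step 5

**Ring A**

Step 1
Reactants: 1 2,6-dimethoxytoluene; 2 bis(pinacolato)diboron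
Product: 3 2-(3,5-dimethoxy-4-methylphenyl)-4,4,5,5-tetramethyl-1,3,2-dioxaborolane
Conditions: [Ir(OMe)(cod)]2 (1.5 mol%), 4,4'-di-tert-butyl-2,2'-bipyridine (3 mol%), B2pin2 (1.0 equiv), THF, 80 °C
Reagents that add atoms: bis(pinacolato)diboron (2), CC1(C)OB(OC1(C)C)B1OC(C)(C)C(C)(C)O1
Why: Iridium-catalysed aromatic C–H borylation is governed by sterics, so the only ring C–H of 1 without an ortho substituent (C4, para to the methyl) should be borylated.

Step 2
Reactants: 3 2-(3,5-dimethoxy-4-methylphenyl)-4,4,5,5-tetramethyl-1,3,2-dioxaborolane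
Product: 4 5-chloro-1,3-dimethoxy-2-methylbenzene
Conditions: CuCl2 (3 equiv), MeOH/H2O 1:1, 80 °C
Reagents that add atoms: CuCl2, Cl[Cu]Cl
Why: Copper-mediated chlorodeboronation of an arylboronic ester replaces the boryl group by chlorine at the same carbon, so the chlorine ends up meta to both methoxy groups.

Step 3
Reactants: 4 5-chloro-1,3-dimethoxy-2-methylbenzene
Product: 5 5-chloro-3-methoxy-2-methylphenol
Conditions: NaSEt (2.5 equiv), DMF, 120 °C; then 1 M HCl
Reagents that add atoms: none
Why: Thiolate SN2 O-demethylation should stop after one methyl because the phenoxide formed deactivates the second ether, and a chloride meta to both oxygens is not activated for SNAr.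

Step 4
Reactants: 5 5-chloro-3-methoxy-2-methylphenol
Product: 6 (5-chloro-3-methoxy-2-methylphenoxy)triisopropylsilane
Conditions: TIPSCl (1.3 equiv), imidazole (2.5 equiv), DMF, 40 °C
Reagents that add atoms: triisopropylsilyl chloride, CC(C)[Si](Cl)(C(C)C)C(C)C
Why: Imidazole-promoted O-silylation of a phenol gives a bulky silyl ether that tolerates organolithiums and does not direct lithiation.

Step 5
Reactants: 6 (5-chloro-3-methoxy-2-methylphenoxy)triisopropylsilane; 7 methyllithium; 8 carbon dioxide
Product: 12 2-methoxy-3,6-dimethyl-4-(triisopropylsilyloxy)benzoic acid, via chloroaryllithium 9 (not isolated), via aryne 10 (not isolated), via aryllithium 11 (not isolated)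
Conditions: s-BuLi (1.05 equiv), THF, −90 °C, 1 h; MeLi (4 equiv, Et2O), −90 → −10 °C; CO2 (g), −78 °C → rt; then cold 1 M HCl to pH 3
Reagents that add atoms: methyllithium (7), [Li]C; carbon dioxide (8), O=C=O
Why: s-BuLi should remove the ring proton on the carbon flanked by OMe and Cl, the most acidic site and the one where lithium is held by the methoxy oxygen, to give 9, which loses LiCl on warming and forms aryne 10 across the carbons that become C1 and C6 of ring A. Methyllithium, present in excess, should add to the aryne carbon remote from OMe (C6), because the σ-withdrawing methoxy group distorts the aryne so that this carbon is the more electrophilic one and the carbanion developing at C1 is stabilised inductively and by O–Li chelation; aryllithium 11 is then trapped by CO2, so the C6–CH3 and C1–CO2H bonds form in one flask. The closest known reaction type is ortho-lithiation of 3-haloanisoles followed by aryne formation, organolithium addition and carboxylation to 6-alkyl-2-methoxybenzoic acids. No ring is closed and no stereocentre is formed. Two selectivities are needed: the site of deprotonation, secured by the coordinating OMe against the bulky, poorly coordinating silyloxy group that shields the other position next to Cl, and the direction of addition to the aryne, secured by the OMe on the adjacent carbon; full consumption of s-BuLi before warming and excess MeLi should suppress s-butyl and aryl–aryl adducts.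

Step 6
Reactants: 12 2-methoxy-3,6-dimethyl-4-(triisopropylsilyloxy)benzoic acid
Product: 13 benzyl 2-methoxy-3,6-dimethyl-4-(triisopropylsilyloxy)benzoate
Conditions: BnBr (1.2 equiv), KHCO3 (1.5 equiv), DMF, rt
Reagents that add atoms: benzyl bromide, BrCc1ccccc1
Why: Carboxylate O-alkylation is an SN2 reaction at the benzylic carbon of BnBr and so is insensitive to the two ortho substituents of the acid, while bicarbonate is too mild to cleave the silyl ether.

Step 7
Reactants: 13 benzyl 2-methoxy-3,6-dimethyl-4-(triisopropylsilyloxy)benzoate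
Product: 14 benzyl 4-hydroxy-2-methoxy-3,6-dimethylbenzoate
Conditions: TBAF (1.1 equiv), AcOH (1.1 equiv), THF, 0 °C
Reagents that add atoms: none
Why: Fluoride-mediated desilylation buffered with acetic acid should free the phenol without touching the benzyl ester.

**Rings B and C**

Step 8
Reactants: 15 2,5-dimethylresorcinol
Product: 16 2,4-dihydroxy-3,6-dimethylbenzaldehyde
Conditions: POCl3 (1.2 equiv), DMF, 0 °C → rt; then H2O, 50 °C
Reagents that add atoms: N,N-dimethylformamide, CN(C)C=O; water, O
Why: Vilsmeier–Haack formylation attacks one of the two equivalent ring positions ortho and para to the hydroxyl groups, and the aldehyde formed deactivates the ring against a second formylation.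

Step 9
Reactants: 16 2,4-dihydroxy-3,6-dimethylbenzaldehyde
Product: 17 2,4-bis(benzyloxy)-3,6-dimethylbenzaldehyde
Conditions: BnBr (2.5 equiv), K2CO3 (3 equiv), DMF, 60 °C
Reagents that add atoms: benzyl bromide, BrCc1ccccc1
Why: Williamson etherification under forcing conditions should benzylate both phenols, including the hydrogen-bonded one next to the aldehyde.

Step 10
Reactants: 17 2,4-bis(benzyloxy)-3,6-dimethylbenzaldehyde
Product: 18 2,4-bis(benzyloxy)-3,6-dimethylbenzoic acid
Conditions: NaClO2, NaH2PO4, 2-methyl-2-butene (excess), t-BuOH/THF/H2O, rt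
Reagents that add atoms: sodium chlorite, [Na+].[O-]Cl=O
Why: Pinnick oxidation converts hindered aryl aldehydes to acids, and the alkene scavenger removes HOCl before it can chlorinate the electron-rich ring.

Step 11
Reactants: 16 2,4-dihydroxy-3,6-dimethylbenzaldehyde
Product: 19 2-hydroxy-4-methoxy-3,6-dimethylbenzaldehyde
Conditions: MeI (1.1 equiv), K2CO3 (1.1 equiv), acetone, rt
Reagents that add atoms: iodomethane, CI
Why: In this Williamson methylation the hydroxyl ortho to the aldehyde is held in a hydrogen bond to the carbonyl, so the para hydroxyl should be methylated selectively.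

Step 12
Reactants: 19 2-hydroxy-4-methoxy-3,6-dimethylbenzaldehyde
Product: 20 3-methoxy-2,5,6-trimethylphenol
Conditions: H2 (1 atm), 10% Pd/C, AcOH, cat. HCl, rt
Reagents that add atoms: none
Why: Catalytic hydrogenation of an electron-rich ortho-hydroxybenzaldehyde proceeds through the benzylic alcohol, which undergoes acid-assisted hydrogenolysis to the methyl group.

Step 13
Reactants: 20 3-methoxy-2,5,6-trimethylphenol
Product: 21 4-hydroxy-2-methoxy-3,5,6-trimethylbenzaldehyde
Conditions: Cl2CHOMe (1.3 equiv), TiCl4 (2.2 equiv), CH2Cl2, −10 → 0 °C; then ice/1 M HCl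
Reagents that add atoms: dichloromethyl methyl ether, COC(Cl)Cl; water, O
Why: Rieche formylation can only occur at the single free ring position, which is para to the hydroxyl and ortho to the methoxy group, and this gives the ring B substitution pattern with the phenol free.

**Assembly**

Step 14
Reactants: 18 2,4-bis(benzyloxy)-3,6-dimethylbenzoic acid; 21 4-hydroxy-2-methoxy-3,5,6-trimethylbenzaldehyde
Product: 22 4-formyl-3-methoxy-2,5,6-trimethylphenyl 2,4-bis(benzyloxy)-3,6-dimethylbenzoate
Conditions: TFAA (3 equiv), toluene, rt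
Reagents that add atoms: none
Why: Mixed-anhydride esterification with trifluoroacetic anhydride passes through an acylium ion that the two ortho substituents and the alkoxy groups of 18 favour, so the hindered phenol is acylated without a crowded tetrahedral intermediate.

Step 15
Reactants: 22 4-formyl-3-methoxy-2,5,6-trimethylphenyl 2,4-bis(benzyloxy)-3,6-dimethylbenzoate
Product: 23 4-{[2,4-bis(benzyloxy)-3,6-dimethylbenzoyl]oxy}-2-methoxy-3,5,6-trimethylbenzoic acid
Conditions: NaClO2, NaH2PO4, 2-methyl-2-butene (excess), t-BuOH/THF/H2O, rt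
Reagents that add atoms: sodium chlorite, [Na+].[O-]Cl=O
Why: Pinnick oxidation unmasks the ring B carboxyl under buffered conditions that leave the aryl ester and the benzyl ethers intact.

Step 16
Reactants: 23 4-{[2,4-bis(benzyloxy)-3,6-dimethylbenzoyl]oxy}-2-methoxy-3,5,6-trimethylbenzoic acid; 14 benzyl 4-hydroxy-2-methoxy-3,6-dimethylbenzoate
Product: 24 benzyl 4-[(4-{[2,4-bis(benzyloxy)-3,6-dimethylbenzoyl]oxy}-2-methoxy-3,5,6-trimethylbenzoyl)oxy]-2-methoxy-3,6-dimethylbenzoate
Conditions: TFAA (3 equiv), toluene, rt
Reagents that add atoms: none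
Why: The same trifluoroacetic anhydride esterification through an acylium ion should join the doubly ortho-substituted acid 23 to the phenol of 14, which has only one ortho substituent.

Step 17
Reactants: 24 benzyl 4-[(4-{[2,4-bis(benzyloxy)-3,6-dimethylbenzoyl]oxy}-2-methoxy-3,5,6-trimethylbenzoyl)oxy]-2-methoxy-3,6-dimethylbenzoate
Product: 25 4-({4-[(2,4-dihydroxy-3,6-dimethylbenzoyl)oxy]-2-methoxy-3,5,6-trimethylbenzoyl}oxy)-2-methoxy-3,6-dimethylbenzoic acid (CNP0425440.0)
Conditions: H2 (1 atm), 10% Pd/C, EtOAc, rt
Reagents that add atoms: none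
Why: Catalytic hydrogenolysis removes the two benzyl ethers and the benzyl ester in one operation, while aryl esters, methyl ethers and the free acid are inert.

**Compound list**
1 | 2,6-dimethoxytoluene | COc1cccc(OC)c1C | starting material
2 | bis(pinacolato)diboron | CC1(C)OB(OC1(C)C)B1OC(C)(C)C(C)(C)O1 | starting material
3 | 2-(3,5-dimethoxy-4-methylphenyl)-4,4,5,5-tetramethyl-1,3,2-dioxaborolane | COc1cc(B2OC(C)(C)C(C)(C)O2)cc(OC)c1C | intermediate
4 | 5-chloro-1,3-dimethoxy-2-methylbenzene | COc1cc(Cl)cc(OC)c1C | intermediate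
5 | 5-chloro-3-methoxy-2-methylphenol | COc1cc(Cl)cc(O)c1C | intermediate
6 | (5-chloro-3-methoxy-2-methylphenoxy)triisopropylsilane | COc1cc(Cl)cc(O[Si](C(C)C)(C(C)C)C(C)C)c1C | intermediate
7 | methyllithium | [Li]C | starting material
8 | carbon dioxide | O=C=O | starting material
9 | [6-chloro-2-methoxy-3-methyl-4-(triisopropylsilyloxy)phenyl]lithium | COc1c([Li])c(Cl)cc(O[Si](C(C)C)(C(C)C)C(C)C)c1C | intermediate
10 | 3-methoxy-4-methyl-5-(triisopropylsilyloxy)-1,2-didehydrobenzene | COC1=C(C)C(O[Si](C(C)C)(C(C)C)C(C)C)=CC#C1 | intermediate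
11 | [2-methoxy-3,6-dimethyl-4-(triisopropylsilyloxy)phenyl]lithium | COc1c([Li])c(C)cc(O[Si](C(C)C)(C(C)C)C(C)C)c1C | intermediate
12 | 2-methoxy-3,6-dimethyl-4-(triisopropylsilyloxy)benzoic acid | COc1c(C)c(O[Si](C(C)C)(C(C)C)C(C)C)cc(C)c1C(=O)O | intermediate
13 | benzyl 2-methoxy-3,6-dimethyl-4-(triisopropylsilyloxy)benzoate | COc1c(C)c(O[Si](C(C)C)(C(C)C)C(C)C)cc(C)c1C(=O)OCc1ccccc1 | intermediate
14 | benzyl 4-hydroxy-2-methoxy-3,6-dimethylbenzoate | COc1c(C)c(O)cc(C)c1C(=O)OCc1ccccc1 | intermediate
15 | 2,5-dimethylresorcinol | Cc1cc(O)c(C)c(O)c1 | starting material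
16 | 2,4-dihydroxy-3,6-dimethylbenzaldehyde | Cc1cc(O)c(C)c(O)c1C=O | intermediate
17 | 2,4-bis(benzyloxy)-3,6-dimethylbenzaldehyde | Cc1cc(OCc2ccccc2)c(C)c(OCc2ccccc2)c1C=O | intermediate
18 | 2,4-bis(benzyloxy)-3,6-dimethylbenzoic acid | Cc1cc(OCc2ccccc2)c(C)c(OCc2ccccc2)c1C(=O)O | intermediate
19 | 2-hydroxy-4-methoxy-3,6-dimethylbenzaldehyde | COc1cc(C)c(C=O)c(O)c1C | intermediate
20 | 3-methoxy-2,5,6-trimethylphenol | COc1cc(C)c(C)c(O)c1C | intermediate
21 | 4-hydroxy-2-methoxy-3,5,6-trimethylbenzaldehyde | COc1c(C)c(O)c(C)c(C)c1C=O | intermediate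
22 | 4-formyl-3-methoxy-2,5,6-trimethylphenyl 2,4-bis(benzyloxy)-3,6-dimethylbenzoate | COc1c(C)c(OC(=O)c2c(C)cc(OCc3ccccc3)c(C)c2OCc2ccccc2)c(C)c(C)c1C=O | intermediate
23 | 4-{[2,4-bis(benzyloxy)-3,6-dimethylbenzoyl]oxy}-2-methoxy-3,5,6-trimethylbenzoic acid | COc1c(C)c(OC(=O)c2c(C)cc(OCc3ccccc3)c(C)c2OCc2ccccc2)c(C)c(C)c1C(=O)O | intermediate
24 | benzyl 4-[(4-{[2,4-bis(benzyloxy)-3,6-dimethylbenzoyl]oxy}-2-methoxy-3,5,6-trimethylbenzoyl)oxy]-2-methoxy-3,6-dimethylbenzoate | COc1c(C)c(OC(=O)c2c(C)c(C)c(OC(=O)c3c(C)cc(OCc4ccccc4)c(C)c3OCc3ccccc3)c(C)c2OC)cc(C)c1C(=O)OCc1ccccc1 | intermediate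
25 | 4-({4-[(2,4-dihydroxy-3,6-dimethylbenzoyl)oxy]-2-methoxy-3,5,6-trimethylbenzoyl}oxy)-2-methoxy-3,6-dimethylbenzoic acid (CNP0425440.0) | COc1c(C)c(OC(=O)c2c(C)c(C)c(OC(=O)c3c(C)cc(O)c(C)c3O)c(C)c2OC)cc(C)c1C(=O)O | target

**Step count**
Total: 17 steps. Longest linear sequence: 9 steps (steps 1–7, 16, 17).

**Steps most likely to fail**

Step 5. The chloroaryllithium may lose LiCl before all s-BuLi is consumed, so that s-butyl adds to the aryne. The aryllithiums 9 and 11 may add to the aryne in competition with the less reactive methyllithium aggregates. Deprotonation may also leak to the position next to the silyloxy group. The fallback separates carboxylation from methylation and sets out from 6. Chloroaryllithium 9 is generated as before but quenched with CO2 at −90 °C before any warming, which keeps the chlorine and should give 6-chloro-2-methoxy-3-methyl-4-(triisopropylsilyloxy)benzoic acid F1. Benzylation with BnBr and KHCO3 in DMF gives benzyl 6-chloro-2-methoxy-3-methyl-4-(triisopropylsilyloxy)benzoate F2. Negishi methylation of the aryl chloride (MeZnCl, Pd(OAc)2, SPhos, THF, 60 °C) then installs the C6 methyl and comes back to the route at compound 13.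

Step 14. The phenol of 21 is flanked by two methyl groups and deactivated by the para aldehyde, so capture of the acylium ion may be slow. Trifluoroacetylation of the phenol, loss of the ortho benzyl group from the acylium ion, or Friedel–Crafts acylation of the free ring C position may then take over. The fallback replaces the acylium pathway by a preformed acyl chloride and a phenoxide and sets out from 18. Oxalyl chloride with catalytic DMF in CH2Cl2 gives 2,4-bis(benzyloxy)-3,6-dimethylbenzoyl chloride F3. Phenol 21 is deprotonated with NaH in THF to sodium 4-formyl-3-methoxy-2,5,6-trimethylphenolate F4. The two are combined in THF at 0 °C to rt, and the sequence comes back at compound 22.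

Step 16. Acid 23 carries an acyloxy group para to the carboxyl in place of an alkoxy donor, so acylium formation may be sluggish, and prolonged exposure to the acidic medium may cause acyl exchange at the ester already present. The fallback reverses the order of the two esterifications, so that the ring B acid still has a donor oxygen when it is activated. It sets out from 21. Silylation (TBSCl, imidazole, DMF) gives 4-(tert-butyldimethylsilyloxy)-2-methoxy-3,5,6-trimethylbenzaldehyde F5. Pinnick oxidation gives 4-(tert-butyldimethylsilyloxy)-2-methoxy-3,5,6-trimethylbenzoic acid F6. Esterification with 14 (TFAA, toluene) gives benzyl 4-{[4-(tert-butyldimethylsilyloxy)-2-methoxy-3,5,6-trimethylbenzoyl]oxy}-2-methoxy-3,6-dimethylbenzoate F7. Buffered desilylation (TBAF, AcOH, THF) gives benzyl 4-[(4-hydroxy-2-methoxy-3,5,6-trimethylbenzoyl)oxy]-2-methoxy-3,6-dimethylbenzoate F8. Acylation of F8 with acid 18 (TFAA, toluene) comes back to the route at compound 24.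

**Further compounds**
F1 | step 5 | 6-chloro-2-methoxy-3-methyl-4-(triisopropylsilyloxy)benzoic acid | COc1c(C)c(O[Si](C(C)C)(C(C)C)C(C)C)cc(Cl)c1C(=O)O
F2 | step 5 | benzyl 6-chloro-2-methoxy-3-methyl-4-(triisopropylsilyloxy)benzoate | COc1c(C)c(O[Si](C(C)C)(C(C)C)C(C)C)cc(Cl)c1C(=O)OCc1ccccc1
F3 | step 14 | 2,4-bis(benzyloxy)-3,6-dimethylbenzoyl chloride | Cc1cc(OCc2ccccc2)c(C)c(OCc2ccccc2)c1C(Cl)=O
F4 | step 14 | sodium 4-formyl-3-methoxy-2,5,6-trimethylphenolate | COc1c(C)c([O-])c(C)c(C)c1C=O.[Na+]
F5 | step 16 | 4-(tert-butyldimethylsilyloxy)-2-methoxy-3,5,6-trimethylbenzaldehyde | COc1c(C)c(O[Si](C)(C)C(C)(C)C)c(C)c(C)c1C=O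
F6 | step 16 | 4-(tert-butyldimethylsilyloxy)-2-methoxy-3,5,6-trimethylbenzoic acid | COc1c(C)c(O[Si](C)(C)C(C)(C)C)c(C)c(C)c1C(=O)O
F7 | step 16 | benzyl 4-{[4-(tert-butyldimethylsilyloxy)-2-methoxy-3,5,6-trimethylbenzoyl]oxy}-2-methoxy-3,6-dimethylbenzoate | COc1c(C)c(OC(=O)c2c(C)c(C)c(O[Si](C)(C)C(C)(C)C)c(C)c2OC)cc(C)c1C(=O)OCc1ccccc1
F8 | step 16 | benzyl 4-[(4-hydroxy-2-methoxy-3,5,6-trimethylbenzoyl)oxy]-2-methoxy-3,6-dimethylbenzoate | COc1c(C)c(OC(=O)c2c(C)c(C)c(O)c(C)c2OC)cc(C)c1C(=O)OCc1ccccc1
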